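## Retrosynthetic overview
1. The phenol OH at C1 of ring A comes from Baeyer–Villiger oxidation and formate cleavage of a benzaldehyde, itself made from an ethyl benzoate, so the ester carbon is a placeholder for oxygen.
2. The diaryl ether C2–O comes from SNAr of a salicylate-type phenol on 2-bromo-1-fluoro-4-nitrobenzene; NO2 to NH2 to Br (Sandmeyer) then completes ring B.
3. The 4-OMe comes from selective O-methylation of ethyl 3,5-dibromo-2,4-dihydroxybenzoate, whose bromines and aromaticity both come from Br2 acting on ethyl 2,4-dioxocyclohexane-1-carboxylate.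
4. The ring A carbocycle comes from a Claisen (Dieckmann-type) closure (C2–C3), preceded by the key intermolecular Michael addition of diethyl malonate to methyl vinyl ketone (C1–C6 bond).
5. Ring order: ring A is built first (steps 1–3), and ring B is attached as a preformed benzene (step 5).

Assumption: the target has no stereocentre and no configurationally stable axis, so it is achiral and the drawn compound is the only stereoisomer.

Ring A locants: C1 carries CO2Et (later OH), C2 carries O-aryl, C3 Br, C4 OMe, C5 Br, C6 H.

## Route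

Step 1
Reactants: 1 diethyl malonate; 2 methyl vinyl ketone (but-3-en-2-one)
Product: 3 diethyl 2-(3-oxobutyl)propanedioate
Conditions: NaOEt (0.1 equiv), EtOH, 0 °C to rt (1.5 equiv of 1); distil
Reagents that add atoms: none
Why: Intermolecular Michael addition, in which the soft malonate enolate adds 1,4 to the unhindered enone under catalytic base, excess 1 suppresses double addition, the new bond becomes C1–C6 of ring A, and no stereocentre forms.

Step 2
Reactants: 3 diethyl 2-(3-oxobutyl)propanedioate
Product: 4 ethyl 2,4-dioxocyclohexane-1-carboxylate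
Conditions: NaOEt (1.1 equiv), EtOH, reflux; then aq HCl, 0 °C
Reagents that add atoms: none
Why: Intramolecular Claisen (Dieckmann-type) condensation as in the dimedone synthesis, where only the methyl-ketone enolate can close a six-membered ring onto an ester and deprotonation of the 1,3-dione drives the equilibrium; the C1 stereocentre is racemic, enolisable and erased in step 3.

Step 3
Reactants: 4 ethyl 2,4-dioxocyclohexane-1-carboxylate
Product: 8 ethyl 3,5-dibromo-2,4-dihydroxybenzoate, via monobromo dione 5 (not isolated), via dibromo dione 6 (not isolated), via ethyl 3-bromo-2,4-dihydroxybenzoate 7 (not isolated)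
Conditions: Br2 (3.1 equiv), AcOH, 15 °C to 60 °C; pour into water, recrystallise
Reagents that add atoms: bromine, BrBr
Why: Alpha-bromination and dehydrobromination aromatise the dione, and electrophilic aromatic bromination then fills C3 and C5 (ortho/para to both hydroxyls) while C6, meta to both, stays C–H.

Step 4
Reactants: 8 ethyl 3,5-dibromo-2,4-dihydroxybenzoate
Product: 9 ethyl 3,5-dibromo-2-hydroxy-4-methoxybenzoate
Conditions: MeI (1.1 equiv), K2CO3 (1.05 equiv), acetone, 40 °C
Reagents that add atoms: iodomethane, CI
Why: Williamson ether synthesis with one equivalent of base, selective because the 4-OH (two ortho bromines, para ester) is much the more acidic and the 2-OH is tied up in a hydrogen bond to the ester carbonyl.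

Step 5
Reactants: 9 ethyl 3,5-dibromo-2-hydroxy-4-methoxybenzoate; 10 2-bromo-1-fluoro-4-nitrobenzene
Product: 11 ethyl 3,5-dibromo-2-(2-bromo-4-nitrophenoxy)-4-methoxybenzoate
Conditions: Cs2CO3 (1.5 equiv), 10 (1.3 equiv), DMSO, 80 °C
Reagents that add atoms: none
Why: Nucleophilic aromatic substitution (addition–elimination), in which fluoride para to NO2 and ortho to Br is strongly activated, the caesium phenoxide is poorly solvated in DMSO, and the ring A bromines (meta to the ester) are not activated.

Step 6
Reactants: 11 ethyl 3,5-dibromo-2-(2-bromo-4-nitrophenoxy)-4-methoxybenzoate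
Product: 12 ethyl 2-(4-amino-2-bromophenoxy)-3,5-dibromo-4-methoxybenzoate
Conditions: Fe powder (5 equiv), AcOH/EtOH/H2O, 70 °C; Na2CO3 work-up, filter
Reagents that add atoms: none
Why: Béchamp-type dissolving-metal reduction of the nitro group, which leaves aryl bromides, the ester and the diaryl ether untouched, unlike catalytic hydrogenation.

Step 7
Reactants: 12 ethyl 2-(4-amino-2-bromophenoxy)-3,5-dibromo-4-methoxybenzoate
Product: 14 ethyl 3,5-dibromo-2-(2,4-dibromophenoxy)-4-methoxybenzoate, via arenediazonium bromide 13 (not isolated)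
Conditions: NaNO2 (1.1 equiv), 48% aq HBr, MeCN/H2O, 0 °C; then CuBr (1 equiv), 48% aq HBr, 0 to 60 °C
Reagents that add atoms: hydrobromic acid HBr, Br (source of the new aryl bromine, passed on through CuBr); NaNO2, [Na+].[O-]N=O (its nitrogen is held only in 13 and leaves as N2)
Why: Sandmeyer reaction, where diazotisation and single-electron transfer from monovalent copper (CuBr) give an aryl radical that abstracts bromine exactly where nitrogen sat, and the radical site para to the ether oxygen cannot cyclise.

Step 8
Reactants: 14 ethyl 3,5-dibromo-2-(2,4-dibromophenoxy)-4-methoxybenzoate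
Product: 15 [3,5-dibromo-2-(2,4-dibromophenoxy)-4-methoxyphenyl]methanol
Conditions: i-Bu2AlH (2.5 equiv), CH2Cl2, −78 to 0 °C; aq KNaC4H4O6 (potassium sodium tartrate)
Reagents that add atoms: none
Why: Full ester reduction with an electrophilic aluminium hydride, which at or below 0 °C causes no hydrodebromination or ether cleavage, and going all the way to the alcohol avoids the unreliable partial reduction.

Step 9
Reactants: 15 [3,5-dibromo-2-(2,4-dibromophenoxy)-4-methoxyphenyl]methanol
Product: 16 3,5-dibromo-2-(2,4-dibromophenoxy)-4-methoxybenzaldehyde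
Conditions: Dess–Martin periodinane (1.2 equiv), CH2Cl2, rt
Reagents that add atoms: none
Why: Dess–Martin oxidation, a mild ligand exchange and elimination at hypervalent iodine that stops cleanly at the aldehyde and ignores aryl bromides and ethers.

Step 10
Reactants: 16 3,5-dibromo-2-(2,4-dibromophenoxy)-4-methoxybenzaldehyde
Product: 18 3,5-dibromo-2-(2,4-dibromophenoxy)-4-methoxyphenol, via aryl formate 17 (not isolated)
Conditions: mCPBA (1.5 equiv), CH2Cl2, 40 °C; aq Na2SO3 wash; then MeOH, cat. HCl, rt
Reagents that add atoms: mCPBA (3-chloroperoxybenzoic acid), OOC(=O)c1cccc(Cl)c1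
Why: Baeyer–Villiger (Dakin-type) oxidation, where the ortho-aryloxy and para-methoxy donors favour aryl over hydride migration in the Criegee adduct, and acid-catalysed methanolysis of the formate frees the phenol without touching the ethers.

## Compound list
1 | diethyl malonate | CCOC(=O)CC(=O)OCC | starting material
2 | methyl vinyl ketone (but-3-en-2-one) | CC(=O)C=C | starting material
3 | diethyl 2-(3-oxobutyl)propanedioate | CCOC(=O)C(CCC(C)=O)C(=O)OCC | intermediate
4 | ethyl 2,4-dioxocyclohexane-1-carboxylate (racemic, enolisable) | CCOC(=O)C1CCC(=O)CC1=O | intermediate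
5 | ethyl 3-bromo-2,4-dioxocyclohexane-1-carboxylate (monobromo dione, stereoisomer mixture, not isolated) | CCOC(=O)C1CCC(=O)C(Br)C1=O | intermediate
6 | ethyl 1,3-dibromo-2,4-dioxocyclohexane-1-carboxylate (dibromo dione, stereoisomer mixture, not isolated) | CCOC(=O)C1(Br)CCC(=O)C(Br)C1=O | intermediate
7 | ethyl 3-bromo-2,4-dihydroxybenzoate (not isolated) | CCOC(=O)c1ccc(O)c(Br)c1O | intermediate
8 | ethyl 3,5-dibromo-2,4-dihydroxybenzoate | CCOC(=O)c1cc(Br)c(O)c(Br)c1O | intermediate
9 | ethyl 3,5-dibromo-2-hydroxy-4-methoxybenzoate | CCOC(=O)c1cc(Br)c(OC)c(Br)c1O | intermediate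
10 | 2-bromo-1-fluoro-4-nitrobenzene | O=[N+]([O-])c1ccc(F)c(Br)c1 | starting material
11 | ethyl 3,5-dibromo-2-(2-bromo-4-nitrophenoxy)-4-methoxybenzoate | CCOC(=O)c1cc(Br)c(OC)c(Br)c1Oc1ccc([N+](=O)[O-])cc1Br | intermediate
12 | ethyl 2-(4-amino-2-bromophenoxy)-3,5-dibromo-4-methoxybenzoate | CCOC(=O)c1cc(Br)c(OC)c(Br)c1Oc1ccc(N)cc1Br | intermediate
13 | 3-bromo-4-[2,4-dibromo-6-(ethoxycarbonyl)-3-methoxyphenoxy]benzenediazonium bromide (not isolated) | CCOC(=O)c1cc(Br)c(OC)c(Br)c1Oc1ccc([N+]#N)cc1Br.[Br-] | intermediate
14 | ethyl 3,5-dibromo-2-(2,4-dibromophenoxy)-4-methoxybenzoate | CCOC(=O)c1cc(Br)c(OC)c(Br)c1Oc1ccc(Br)cc1Br | intermediate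
15 | [3,5-dibromo-2-(2,4-dibromophenoxy)-4-methoxyphenyl]methanol | OCc1cc(Br)c(OC)c(Br)c1Oc1ccc(Br)cc1Br | intermediate
16 | 3,5-dibromo-2-(2,4-dibromophenoxy)-4-methoxybenzaldehyde | O=Cc1cc(Br)c(OC)c(Br)c1Oc1ccc(Br)cc1Br | intermediate
17 | 3,5-dibromo-2-(2,4-dibromophenoxy)-4-methoxyphenyl formate (not isolated) | O=COc1cc(Br)c(OC)c(Br)c1Oc1ccc(Br)cc1Br | intermediate
18 | 3,5-dibromo-2-(2,4-dibromophenoxy)-4-methoxyphenol (achiral) | COc1c(Br)cc(O)c(Oc2ccc(Br)cc2Br)c1Br | target

## Totals and risk assessment
Total step count: 10. Longest linear sequence: 10 (1/2 to 18); compound 10 is bought.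

**Step 3 (brominative aromatisation).** The risks are mixtures of bromo-diones, incomplete loss of HBr and over-bromination. The fallback sets out from 4 and comes back at 8, and it separates oxidation from halogenation. Compound 4 is dehydrogenated without halogen over Pd/C (10 wt% zerovalent palladium on carbon) in refluxing mesitylene under a nitrogen sweep. This gives ethyl 2,4-dihydroxybenzoate F1. F1 is then dibrominated as an ordinary resorcinol with Br2 (2.05 equiv) in AcOH at rt, which can only enter C3 and C5, giving 8.

**Step 5 (SNAr of a hindered, electron-poor phenoxide).** The risks are slow conversion and consumption of 10 by side reactions. The fallback sets out from 9 and comes back at 14, so steps 6 and 7 are also bypassed. The aryl group is delivered from hypervalent iodine instead of by addition–elimination.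
- Commercial 2,4-dibromo-1-iodobenzene is oxidised with mCPBA and TsOH·H2O in CH2Cl2/CF3CH2OH in the presence of anisole. This gives (2,4-dibromophenyl)(4-methoxyphenyl)iodonium tosylate F2.
- The potassium phenoxide of 9 (t-BuOK, THF, 0 °C) is warmed with this salt to 40–60 °C.
- Ligand coupling at trivalent iodine transfers the electron-poorer, ortho-substituted 2,4-dibromophenyl group, with anisyl as the spectator, and gives 14 directly.

**Step 10 (aldehyde Baeyer–Villiger).** The 4-OMe is twisted out of plane by its two bromine neighbours, so hydride migration to the benzoic acid may compete. The fallback sets out from 16 and comes back at 18, and it replaces the migrating competitor H by CH3, which always loses to aryl.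
- MeMgBr (THF, −78 °C, faster than any Br/Mg exchange) adds to 16. This gives racemic 1-[3,5-dibromo-2-(2,4-dibromophenoxy)-4-methoxyphenyl]ethanol F3.
- Dess–Martin oxidation gives 1-[3,5-dibromo-2-(2,4-dibromophenoxy)-4-methoxyphenyl]ethanone F4.
- Trifluoroperacetic acid (urea·H2O2, (CF3CO)2O, Na2HPO4, CH2Cl2, 0 °C to rt) gives 3,5-dibromo-2-(2,4-dibromophenoxy)-4-methoxyphenyl acetate F5.
- Methanolysis (cat. K2CO3, MeOH, rt, then dilute HCl) gives 18.

## Further compounds
F1 | step 3 | ethyl 2,4-dihydroxybenzoate | CCOC(=O)c1ccc(O)cc1O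
F2 | step 5 | (2,4-dibromophenyl)(4-methoxyphenyl)iodonium tosylate | COc1ccc([I+]c2ccc(Br)cc2Br)cc1.Cc1ccc(S(=O)(=O)[O-])cc1
F3 | step 10 | 1-[3,5-dibromo-2-(2,4-dibromophenoxy)-4-methoxyphenyl]ethanol (racemic) | CC(O)c1cc(Br)c(OC)c(Br)c1Oc1ccc(Br)cc1Br
F4 | step 10 | 1-[3,5-dibromo-2-(2,4-dibromophenoxy)-4-methoxyphenyl]ethanone | CC(=O)c1cc(Br)c(OC)c(Br)c1Oc1ccc(Br)cc1Br
F5 | step 10 | 3,5-dibromo-2-(2,4-dibromophenoxy)-4-methoxyphenyl acetate | CC(=O)Oc1cc(Br)c(OC)c(Br)c1Oc1ccc(Br)cc1Br
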